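The quinone ring (ring A, atoms C1–C6) is cut at C2–C3 and C4–C5. The key step exploits the fact that C3 (nonadecyl) and C4 (oxygenated) sit side by side next to the run C5(OMe)–C6(H)–C1(O)–C2. A Diels–Alder reaction of a chain-bearing ynal with a 1,1-dimethoxy-3-silyloxybutadiene, followed by loss of methanol, assembles the complete benzene ring in one operation. Chain, methoxy group and C1 oxygen are placed regiospecifically, and a formyl group marks C4. The precursors are docos-2-ynal and 1,1-dimethoxy-3-(trimethylsilyloxy)buta-1,3-diene. Dakin oxidation, quinone formation and Thiele–Winter acetoxylation at C2 then deliver the hydroxyquinone.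

Key step: step 5

Assumption: the side chain in the target SMILES is read as nonadecyl (nineteen carbons), so the target is achiral 2-hydroxy-5-methoxy-3-nonadecyl-1,4-benzoquinone. Ring atoms are numbered C1(=O), C2(OH), C3(nonadecyl), C4(=O), C5(OMe), C6(H) throughout.

Step 1
Reactants: 1 1-bromononadecane; 2 lithium acetylide–ethylenediamine complex (LiC≡CH·H2NCH2CH2NH2)
Product: 3 henicos-1-yne
Conditions: DMSO/THF, 0 °C → rt
Reagents that add atoms: none
Why: SN2 alkylation of an acetylide by an unhindered primary bromide in a dipolar aprotic medium is the standard entry to long-chain terminal alkynes.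

Step 2
Reactants: 3 henicos-1-yne
Product: 6 docos-2-ynal, via lithium henicos-1-yn-1-ide 4 (not isolated), via lithium 1-(dimethylamino)docos-2-yn-1-olate 5 (not isolated)
Conditions: n-BuLi, THF, −40 → 0 °C; DMF, −40 °C → rt; inverse quench into aq KH2PO4/MTBE, 0 °C
Reagents that add atoms: N,N-dimethylformamide, CN(C)C=O
Why: Formylation of a lithium acetylide with DMF gives a stable hemiaminal alkoxide that releases the ynal only in the buffered acidic inverse quench, where dimethylamine is protonated before it can add to the triple bond.

Step 3
Reactants: 7 1,1-dimethoxyethene; 8 acetyl chloride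
Product: 9 4,4-dimethoxybut-3-en-2-one
Conditions: Et3N, Et2O, 0 °C → rt
Reagents that add atoms: none
Why: C-acylation of a ketene acetal, in which the nucleophilic CH2 carbon attacks the acid chloride and Et3N deprotonates the resulting dimethoxycarbenium ion to give the push–pull enone.

Step 4
Reactants: 9 4,4-dimethoxybut-3-en-2-one
Product: 10 1,1-dimethoxy-3-(trimethylsilyloxy)buta-1,3-diene
Conditions: TMSCl, Et3N, ZnCl2 (cat.), Et2O/toluene, rt → 40 °C; filtration, distillation
Reagents that add atoms: chlorotrimethylsilane, C[Si](C)(C)Cl
Why: Soft enolisation and O-silylation of the methyl ketone, the only enolisable position, gives the cross-conjugated silyl enol ether without touching the ketene acetal.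

Step 5
Reactants: 6 docos-2-ynal; 10 1,1-dimethoxy-3-(trimethylsilyloxy)buta-1,3-diene
Product: 13 4-hydroxy-2-methoxy-6-nonadecylbenzaldehyde, via cyclohexa-1,4-diene cycloadduct 11 (not isolated), via aryl trimethylsilyl ether 12 (not isolated)
Conditions: 10 (excess, freshly distilled), toluene, rt → 80 °C; then 1 M HCl, THF, rt
Reagents that add atoms: none
Why: The electron-rich diene 10 and the electron-poor ynal 6 should combine in an asynchronous, normal-electron-demand [4+2] cycloaddition in which the CH2 terminus of 10 bonds to the beta alkyne carbon carrying the chain (C2–C3) and the ketene acetal carbon bonds to the alpha carbon carrying the formyl group (C4–C5). The closest known reaction type is the Diels–Alder addition and aromatisation of 1,1-dialkoxy-3-silyloxybutadienes with acetylenic carbonyl compounds, which gives resorcinol monoethers. Ring A, the only ring formed, is closed by this intermolecular cycloaddition, which makes both ring bonds of the six-membered carbocycle in one step; adduct 11 then aromatises by 1,4-elimination of methanol from the acetal carbon C5 and the C2 methylene, and dilute acid completes this and cleaves silyl ether 12. No stereocentre is created. The step needs regioselectivity, secured by the matched polarisation of the partners (most nucleophilic diene terminus to the electrophilic beta carbon), and chemoselectivity for the triple bond over the formyl group, favoured by a purely thermal reaction in toluene without any Lewis acid.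

Step 6
Reactants: 13 4-hydroxy-2-methoxy-6-nonadecylbenzaldehyde
Product: 15 2-methoxy-6-nonadecylbenzene-1,4-diol, via aryl formate 14 (not isolated)
Conditions: 30% H2O2, NaOH, THF/H2O, 0 °C → rt, Ar; then Na2S2O3, 1 M HCl
Reagents that add atoms: hydrogen peroxide, OO
Why: Dakin oxidation, in which hydroperoxide adds to the formyl group, the electron-rich para-phenoxide aryl group migrates to oxygen and the resulting formate is saponified in situ, so that C4 becomes oxygen-bearing.

Step 7
Reactants: 15 2-methoxy-6-nonadecylbenzene-1,4-diol
Product: 16 2-methoxy-6-nonadecylcyclohexa-2,5-diene-1,4-dione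
Conditions: FeCl3, EtOH/THF/H2O, rt
Reagents that add atoms: none
Why: Two-electron oxidation of an electron-rich hydroquinone to the para-quinone by FeCl3 is a standard mild method that leaves the methyl ether and the chain untouched.

Step 8
Reactants: 16 2-methoxy-6-nonadecylcyclohexa-2,5-diene-1,4-dione
Product: 17 5-methoxy-3-nonadecylbenzene-1,2,4-triyl triacetate
Conditions: Ac2O, H2SO4 (cat.), rt → 40 °C; ice-water
Reagents that add atoms: acetic anhydride, CC(=O)OC(C)=O
Why: Thiele–Winter acetoxylation, in which acetate adds in conjugate fashion at C2 (beta to the C4 carbonyl, which is not deactivated by vinylogous-ester donation from the methoxy group, and away from the electron-rich C6), followed by enolisation and exhaustive acetylation.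

Step 9
Reactants: 17 5-methoxy-3-nonadecylbenzene-1,2,4-triyl triacetate
Product: 19 irisoquin C (2-hydroxy-5-methoxy-3-nonadecylcyclohexa-2,5-diene-1,4-dione), via 5-methoxy-3-nonadecylbenzene-1,2,4-triol 18 (not isolated)
Conditions: HCl (cat.), MeOH/THF, 50 °C, Ar; evaporate; aq FeCl3, EtOAc, rt
Reagents that add atoms: none
Why: Acid-catalysed methanolysis of the three aryl acetates (methanol cannot alter the methyl ether) should release the benzenetriol, whose para-related hydroxyls at C1 and C4 are oxidised by FeCl3 to the quinone while the C2 hydroxyl remains.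

Compound list
1 | 1-bromononadecane | CCCCCCCCCCCCCCCCCCCBr | starting material
2 | lithium acetylide–ethylenediamine complex (LiC≡CH·H2NCH2CH2NH2) | [Li+].[C-]#C.NCCN | starting material
3 | henicos-1-yne | CCCCCCCCCCCCCCCCCCCC#C | intermediate
4 | lithium henicos-1-yn-1-ide | CCCCCCCCCCCCCCCCCCCC#C[Li] | intermediate (not isolated)
5 | lithium 1-(dimethylamino)docos-2-yn-1-olate (racemic) | CCCCCCCCCCCCCCCCCCCC#CC(O[Li])N(C)C | intermediate (not isolated)
6 | docos-2-ynal | CCCCCCCCCCCCCCCCCCCC#CC=O | intermediate
7 | 1,1-dimethoxyethene | C=C(OC)OC | starting material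
8 | acetyl chloride | CC(Cl)=O | starting material
9 | 4,4-dimethoxybut-3-en-2-one | CC(=O)C=C(OC)OC | intermediate
10 | 1,1-dimethoxy-3-(trimethylsilyloxy)buta-1,3-diene | COC(OC)=CC(=C)O[Si](C)(C)C | intermediate
11 | 6,6-dimethoxy-2-nonadecyl-4-(trimethylsilyloxy)cyclohexa-1,4-diene-1-carbaldehyde | CCCCCCCCCCCCCCCCCCCC1=C(C=O)C(OC)(OC)C=C(O[Si](C)(C)C)C1 | intermediate (not isolated)
12 | 2-methoxy-6-nonadecyl-4-(trimethylsilyloxy)benzaldehyde | CCCCCCCCCCCCCCCCCCCc1cc(O[Si](C)(C)C)cc(OC)c1C=O | intermediate (not isolated)
13 | 4-hydroxy-2-methoxy-6-nonadecylbenzaldehyde | CCCCCCCCCCCCCCCCCCCc1cc(O)cc(OC)c1C=O | intermediate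
14 | 4-hydroxy-2-methoxy-6-nonadecylphenyl formate | CCCCCCCCCCCCCCCCCCCc1cc(O)cc(OC)c1OC=O | intermediate (not isolated)
15 | 2-methoxy-6-nonadecylbenzene-1,4-diol | CCCCCCCCCCCCCCCCCCCc1cc(O)cc(OC)c1O | intermediate
16 | 2-methoxy-6-nonadecylcyclohexa-2,5-diene-1,4-dione | CCCCCCCCCCCCCCCCCCCC1=CC(=O)C=C(OC)C1=O | intermediate
17 | 5-methoxy-3-nonadecylbenzene-1,2,4-triyl triacetate | CCCCCCCCCCCCCCCCCCCc1c(OC(C)=O)c(OC(C)=O)cc(OC)c1OC(C)=O | intermediate
18 | 5-methoxy-3-nonadecylbenzene-1,2,4-triol | CCCCCCCCCCCCCCCCCCCc1c(O)c(O)cc(OC)c1O | intermediate (not isolated)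
19 | irisoquin C, 2-hydroxy-5-methoxy-3-nonadecylcyclohexa-2,5-diene-1,4-dione | CCCCCCCCCCCCCCCCCCCC1=C(O)C(=O)C=C(OC)C1=O | target

Total step count: 9.
Longest linear sequence: 7 steps (1 → 3 → 6 → 13 → 15 → 16 → 17 → 19, steps 1, 2, 5, 6, 7, 8, 9). The diene branch (7 and 8 → 9 → 10, steps 3 and 4) joins at step 5.

Steps most likely to fail

Step 5. The very nucleophilic diene may attack the formyl carbon (hetero-Diels–Alder or Mukaiyama-type aldol addition) instead of adding across the triple bond, and the moisture-sensitive diene may be lost by hydrolysis before it reacts. Fallback, from 3 back to 13: the aldehyde oxidation level is postponed. Henicos-1-yne 3 is deprotonated with n-BuLi and trapped with methyl chloroformate to give methyl docos-2-ynoate F1. Thermal cycloaddition of F1 with diene 10 (toluene or xylene, 110–130 °C, then dilute HCl) uses an ester dienophile whose carbonyl group cannot compete. With the same regiochemistry it should give methyl 4-hydroxy-2-methoxy-6-nonadecylbenzoate F2. Reduction with LiAlH4 in THF at 0 °C to rt, stopped as soon as the ester is consumed, gives 4-(hydroxymethyl)-3-methoxy-5-nonadecylphenol F3. Selective benzylic oxidation with MnO2 in CH2Cl2 then returns to aldehyde 13.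

Step 8. Acetate may add at C6 beside the methoxy group instead of at C2, the strong acid may cleave the methyl ether, or the poorly soluble quinone may react incompletely. Fallback, from 16 directly to 19: nucleophilic epoxidation with t-BuOOH/DBU in THF at 0 °C attacks the C2=C3 double bond, the one without a donor substituent. It gives racemic 3-methoxy-1-nonadecyl-7-oxabicyclo[4.1.0]hept-3-ene-2,5-dione F4. Acid-promoted isomerisation of this epoxide (cold concentrated H2SO4, the way 2-alkylnaphthoquinone oxides are turned into 2-hydroxy-3-alkylnaphthoquinones) opens the C3–O bond with loss of the C2 proton. This places the hydroxyl at C2 and gives target 19, bypassing 17 and 18.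

Step 6. The electron-rich hydroquinone may be over-oxidised by alkaline peroxide (quinone formation followed by epoxidation or ring cleavage), or peroxide addition to the doubly ortho-substituted formyl group may be too slow. Fallback, from 13 back to 15: the phenol is acetylated (Ac2O, pyridine) to give 4-formyl-3-methoxy-5-nonadecylphenyl acetate F5. Baeyer–Villiger oxidation with mCPBA in CH2Cl2 (NaHCO3 buffer), under non-basic conditions in which no free hydroquinone is present, gives 4-(formyloxy)-3-methoxy-5-nonadecylphenyl acetate F6. Acid-catalysed methanolysis of both esters (HCl cat., MeOH/THF, Ar) gives hydroquinone 15.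

Further compounds
F1 | step 5 | methyl docos-2-ynoate | CCCCCCCCCCCCCCCCCCCC#CC(=O)OC
F2 | step 5 | methyl 4-hydroxy-2-methoxy-6-nonadecylbenzoate | CCCCCCCCCCCCCCCCCCCc1cc(O)cc(OC)c1C(=O)OC
F3 | step 5 | 4-(hydroxymethyl)-3-methoxy-5-nonadecylphenol | CCCCCCCCCCCCCCCCCCCc1cc(O)cc(OC)c1CO
F4 | step 8 | 3-methoxy-1-nonadecyl-7-oxabicyclo[4.1.0]hept-3-ene-2,5-dione (racemic, cis-fused; one enantiomer drawn) | CCCCCCCCCCCCCCCCCCC[C@@]12O[C@@H]1C(=O)C=C(OC)C2=O
F5 | step 6 | 4-formyl-3-methoxy-5-nonadecylphenyl acetate | CCCCCCCCCCCCCCCCCCCc1cc(OC(C)=O)cc(OC)c1C=O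
F6 | step 6 | 4-(formyloxy)-3-methoxy-5-nonadecylphenyl acetate | CCCCCCCCCCCCCCCCCCCc1cc(OC(C)=O)cc(OC)c1OC=O
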